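The readings were generated by integration with made-up constants.

Slowness is what you notice first: after 80.0 min the theta flask, charged with 0.051 M substrate, reads 61% of it as product, and loading more substrate looks like the cure. You are about to repeat that idea at the charges below.

| setting | theta | eta | dusk | winter | autumn |
|---|---|---|---|---|---|
| substrate | 0.051 M | 0.49 M | 0.060 M | 0.20 M | 0.60 M |
| partner | 0.247 M | 0.247 M | 0.247 M | 0.247 M | 0.247 M |
| free catalyst | 3.8 mM | 3.8 mM | 3.8 mM | 3.8 mM | 3.8 mM |
| remark | run made earlier | run made earlier |  |  |  |
| time |  |  | 80 min | 80 min | 80 min |

| run | time / min | product / % |
|---|---|---|
| theta | 12.0 | 7 |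
| theta | 25.0 | 18 |
| theta | 40.0 | 33 |
| theta | 50.0 | 39 |
| theta | 60.0 | 47 |
| theta | 80.0 | 61 |
| eta | 6.00 | 3 |
| eta | 10.0 | 1 |
| eta | 20.0 | 4 |
| eta | 30.0 | 9 |
| eta | 50.0 | 14 |
| eta | 80.0 | 14 |

(each reading ± 2 percentage points)

- a reading or a percentage of product counts all its forms, free or not
- the concentration of product that is asked is that of its free form alone
- "hardly changes" means that all values lie within two and a half points (for a concentration: within two and a half percent of the largest)

- [product] (only what is free in solution) at the end for dusk, winter, autumn, in this order
- how that number moves from the first to the last of them (rises, then falls / rises all the way / falls, then rises / falls all the way / hardly changes)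

The eta flask seems to contradict the cure. It holds ten times the substrate of theta, yet at the same time it reads counted product of 0.0686 M against 0.0311 M, which is twice as much. Divide the logarithm of that product ratio by the logarithm of the substrate ratio. This end order, the power by which counted product at the end follows the substrate charged with partner and catalyst held fixed, comes, as a reading, to 0.349. On this reading, a doubling of substrate between these charges buys a factor of 1.27. The two numbers now fit: theta and eta share their partner and catalyst charges, and I take so low an order for saturation, with the rate following one of those.

On that line I reckon counted product at the end as 0.0329 M for dusk, 0.0502 M for winter and 0.0736 M for autumn, rising all the way. Free product lies below these by whatever is bound. The readings count all forms and cannot show that amount, so watch it in autumn.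

The forecast, reading “a fixed absolute cap” from eta, gives 0.034 M, 0.063 M and 0.066 M, rises all the way.

The flask gives 0.0336 M, 0.0464 M and 0.0299 M: rises, then falls.

    free catalyst + open intermediate ⇌ catalyst intermediate (K = 45.0 M⁻¹, k = 268 M⁻¹ min⁻¹)
    substrate + product ⇌ idle adduct, settled at all times (K = 4.70 M⁻¹)
    substrate + free catalyst → free catalyst + open intermediate (k = 8.12 M⁻¹ min⁻¹)
    partner + catalyst intermediate → free catalyst + product (k = 1.51 M⁻¹ min⁻¹)

Autumn counts 0.0757 M of product in all forms, close to the 0.0736 M from the end order, while winter, the second test, counts 0.0616 M, above its reckoned 0.0502 M. Part of the downturn in free product comes from substrate and product tying up as idle adduct, together with the length of the run. Without that tying up, autumn ends at 0.0759 M instead of 0.0299 M, and an autumn run of 800 min ends at 0.197 M.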